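**Plan**
1. Retrosynthesis: the seven benzyl ethers are cut last; then the interflavan bond C4(upper)–C8(lower), to an 8-metallated lower unit and a (2S)-flavanone whose C4 oxygen is removed by hydride; then, in the lower unit, O1–C8a and C2–C3 of ring C together, which leaves the ring-B aldehyde and a ring-A fluoroarene that carries C4 and a masked carbanionic C3.
2. Forward: ring A from 1,3,5-trifluorobenzene, C4 by formylation, C3 as a 2-silyl-1,3-dithiane, ring C of the lower unit closed in one operation with 3,4-bis(benzyloxy)benzaldehyde, then C3 ketone, cis alcohol, C8 bromide, union with the upper flavanone, C4 reduction, debenzylation.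
3. Enabling feature: in ring A of the lower unit the oxygens on C5 and C7 are meta to C8a, so a fluorine on C8a stays displaceable by the C2 alkoxide. C3 is an oxygen-bearing carbon that can be carried as a dithiane acyl-anion equivalent, and the fluoride leaving C8a is the ion that frees the C3 carbanion from silicon.
4. Stereochemistry: lower C2 and C3 by Ru-catalysed hydrogenation with dynamic kinetic resolution of the flavan-3-one (C2 is labile next to the carbonyl); upper C2 by Pd-catalysed asymmetric conjugate addition to a chromone; upper C4 by hydride delivery anti to the C2 aryl group (2,4-cis).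

Key step: step 6

Assumption: the antipodes of the chiral ligands in steps 8 and 12 are named by analogy with 2-arylcyclohexanones and 3-substituted cyclohexenones; if a test run shows the opposite sense, the mirror-image ligand is used.

Step 1
Reactants: 1 1,3,5-trifluorobenzene; 2 benzyl alcohol
Product: 3 1,3-bis(benzyloxy)-5-fluorobenzene
Conditions: NaH (2.2 equiv), 2 (2.1 equiv), NMP, 0 → 100 °C
Reagents that add atoms: none
Why: Twofold nucleophilic aromatic substitution by benzyloxide should stop after two fluorides, because each fluorine lost removes an inductive activator of the ring.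

Step 2
Reactants: 3 1,3-bis(benzyloxy)-5-fluorobenzene
Product: 4 2,4-bis(benzyloxy)-6-fluorobenzaldehyde
Conditions: POCl3, DMF, 0 → 60 °C; then H2O
Reagents that add atoms: N,N-dimethylformamide CN(C)C=O; water O
Why: Vilsmeier–Haack formylation should go to the carbon ortho and para to the two benzyloxy groups that is flanked by the small fluorine, the site between the two benzyloxy groups being more hindered.

Step 3
Reactants: 4 2,4-bis(benzyloxy)-6-fluorobenzaldehyde
Product: 5 [2,4-bis(benzyloxy)-6-fluorophenyl]methanol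
Conditions: NaBH4, MeOH/THF, 0 °C
Reagents that add atoms: none
Why: Borohydride reduction of an aromatic aldehyde; nothing else in 4 is reducible.

Step 4
Reactants: 5 [2,4-bis(benzyloxy)-6-fluorophenyl]methanol
Product: 6 1,5-bis(benzyloxy)-2-(bromomethyl)-3-fluorobenzene
Conditions: CBr4, PPh3, CH2Cl2, 0 °C; used at once without chromatography
Reagents that add atoms: carbon tetrabromide BrC(Br)(Br)Br
Why: Appel bromination is neutral and so avoids the acid that would ionise this electron-rich benzylic system.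

Step 5
Reactants: 7 2-(trimethylsilyl)-1,3-dithiane; 6 1,5-bis(benzyloxy)-2-(bromomethyl)-3-fluorobenzene
Product: 8 2-[2,4-bis(benzyloxy)-6-fluorobenzyl]-2-(trimethylsilyl)-1,3-dithiane
Conditions: 7, n-BuLi, THF, −78 → −20 °C; then 6, −78 → 0 °C
Reagents that add atoms: none
Why: Corey–Seebach alkylation in which the lithio dithiane is formed before the fluoroarene is added, so that no lithium base meets the acidic C–H next to fluorine, and the benzylic bromide is taken by SN2.

Step 6
Reactants: 8 2-[2,4-bis(benzyloxy)-6-fluorobenzyl]-2-(trimethylsilyl)-1,3-dithiane; 9 3,4-bis(benzyloxy)benzaldehyde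
Product: 11 (±)-5,7-bis(benzyloxy)-2-[3,4-bis(benzyloxy)phenyl]spiro[chromane-3,2'-[1,3]dithiane], via caesium alkoxide adduct 10 (not isolated)
Conditions: CsF (1.5 equiv), 18-crown-6 (0.2 equiv), 4 Å MS, DMF, 0 → 23 °C, then 90 °C
Reagents that add atoms: none
Why: Proposed new method: fluoride attacks silicon of 8 and releases the sulfur-stabilised C3 carbanion, which adds to the aldehyde carbon of 9 (C2–C3 bond) to give alkoxide 10, and this alkoxide attacks C8a ipso to fluorine through a Meisenheimer complex and expels fluoride (O1–C8a bond), the fluoride returning to desilylate the next molecule of 8 or to free 10 from its O-silyl ether. The closest known reaction types are the Lewis-base-triggered addition of 2-silyl-1,3-dithianes to aldehydes and the intramolecular alkoxide SNAr on 3,5-dialkoxyfluoroarenes that closes flavan pyran rings; what is new is their coupling through one fluoride relay. Ring C closes by a 6-exo-trig addition at C8a (with respect to the C8a=C8 bond), this fluorine-bearing carbon being the only electrophilic site within reach of the tethered alkoxide. The single new stereocenter C2 is formed without control and on purpose, since it becomes epimerisable next to the C3 carbonyl and is fixed in step 8. The step needs carbanion formation without a lithium base, which would metalate C8 next to fluorine, and the C–Si bond as latent nucleophile secures this; it also needs an alkoxide that is not lost by enolisation, which the non-enolisable aldehyde and the dithioketal-masked C3 secure.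

Step 7
Reactants: 11 (±)-5,7-bis(benzyloxy)-2-[3,4-bis(benzyloxy)phenyl]spiro[chromane-3,2'-[1,3]dithiane]
Product: 12 (±)-5,7-bis(benzyloxy)-2-[3,4-bis(benzyloxy)phenyl]chroman-3-one
Conditions: Hg(ClO4)2·3H2O, CaCO3, THF/H2O, 0 °C
Reagents that add atoms: water O
Why: Thiophilic mercury-assisted dithioketal hydrolysis under buffered conditions should unmask the C3 ketone without touching the benzyl ethers or the electron-rich rings.

Step 8
Reactants: 12 (±)-5,7-bis(benzyloxy)-2-[3,4-bis(benzyloxy)phenyl]chroman-3-one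
Product: 13 (2R,3R)-5,7-bis(benzyloxy)-2-[3,4-bis(benzyloxy)phenyl]chroman-3-ol
Conditions: RuCl2[(R)-Xyl-SDP][(S,S)-DPEN] (1 mol %), t-BuOK (20 mol %), H2 (50 atm), i-PrOH/THF, 25 °C
Reagents that add atoms: none
Why: Noyori asymmetric hydrogenation with dynamic kinetic resolution: C2, benzylic and next to the ketone, should epimerise under t-BuOK faster than reduction, and the catalyst should reduce the (2R) ketone from the face opposite the C2 aryl group, which sets C3 cis to C2 and both as R.

Step 9
Reactants: 13 (2R,3R)-5,7-bis(benzyloxy)-2-[3,4-bis(benzyloxy)phenyl]chroman-3-ol; 14 benzyl bromide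
Product: 15 (2R,3R)-3,5,7-tris(benzyloxy)-2-[3,4-bis(benzyloxy)phenyl]chromane
Conditions: NaH, 14, n-Bu4NI (cat.), DMF, 0 → 23 °C
Reagents that add atoms: none
Why: Williamson etherification of the secondary alkoxide; the benzyl group is chosen so that it leaves with the others in step 15.

Step 10
Reactants: 15 (2R,3R)-3,5,7-tris(benzyloxy)-2-[3,4-bis(benzyloxy)phenyl]chromane
Product: 16 (2R,3R)-3,5,7-tris(benzyloxy)-2-[3,4-bis(benzyloxy)phenyl]-8-bromochromane
Conditions: NBS, CH2Cl2, −78 → 0 °C
Reagents that add atoms: N-bromosuccinimide O=C1CCC(=O)N1Br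
Why: Electrophilic aromatic bromination; C8 of benzylated flavan-3-ols is the documented site of attack by NBS, ahead of C6.

Step 11
Reactants: 17 7-hydroxy-4H-chromen-4-one; 14 benzyl bromide
Product: 18 7-(benzyloxy)-4H-chromen-4-one
Conditions: K2CO3, DMF, 23 °C
Reagents that add atoms: none
Why: Williamson etherification of the phenol.

Step 12
Reactants: 18 7-(benzyloxy)-4H-chromen-4-one; 19 [4-(benzyloxy)phenyl]boronic acid
Product: 20 (2S)-7-(benzyloxy)-2-[4-(benzyloxy)phenyl]chroman-4-one
Conditions: Pd(OCOCF3)2 (5 mol %), (R)-t-BuPyOx (6 mol %), NH4PF6 (30 mol %), H2O (5 equiv), ClCH2CH2Cl, 60 °C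
Reagents that add atoms: none
Why: Palladium-catalysed asymmetric conjugate addition of an arylboronic acid to a chromone, in which the pyridine-oxazoline ligand controls the face of aryl transfer and should set C2 of the upper unit as S.

Step 13
Reactants: 16 (2R,3R)-3,5,7-tris(benzyloxy)-2-[3,4-bis(benzyloxy)phenyl]-8-bromochromane; 20 (2S)-7-(benzyloxy)-2-[4-(benzyloxy)phenyl]chroman-4-one
Product: 22 (2S)-7-(benzyloxy)-2-[4-(benzyloxy)phenyl]-4-{(2R,3R)-3,5,7-tris(benzyloxy)-2-[3,4-bis(benzyloxy)phenyl]chroman-8-yl}chroman-4-ol (both C4 epimers), via aryllithium 21 (not isolated)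
Conditions: t-BuLi (2.0 equiv), THF, −78 °C; CeCl3, −78 °C; then 20, −78 → −40 °C; aqueous work-up
Reagents that add atoms: none
Why: Bromine–lithium exchange and transmetalation to the less basic organocerium reagent, which should add to the C4 carbonyl instead of enolising it; the C4 configuration is immaterial because the carbinol is ionised in step 14.

Step 14
Reactants: 22 the tertiary alcohol from step 13
Product: 23 (2R,3R)-3,5,7-tris(benzyloxy)-2-[3,4-bis(benzyloxy)phenyl]-8-{(2S,4S)-7-(benzyloxy)-2-[4-(benzyloxy)phenyl]chroman-4-yl}chromane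
Conditions: Et3SiH, CF3CO2H, CH2Cl2, −40 → 0 °C
Reagents that add atoms: none
Why: Ionic hydrogenation: the doubly benzylic C4 cation should take hydride on the face opposite the C2 aryl group (axial attack on the half-chair), which places the two aryl groups of the upper ring cis and sets C4 as S.

Step 15
Reactants: 23 the hepta-O-benzyl ether from step 14
Product: 24 (2R,3R)-2-(3,4-dihydroxyphenyl)-8-[(2S,4S)-7-hydroxy-2-(4-hydroxyphenyl)chroman-4-yl]chromane-3,5,7-triol
Conditions: H2 (1 atm), Pd(OH)2/C, THF/MeOH, 23 °C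
Reagents that add atoms: none
Why: Hydrogenolysis of the seven benzyl ethers; the ring C–O bonds and the interflavan bond should survive these neutral conditions, as they do in proanthocyanidin debenzylations.

**Compound list**
1 | 1,3,5-trifluorobenzene | Fc1cc(F)cc(F)c1 | starting material
2 | benzyl alcohol | OCc1ccccc1 | starting material
3 | 1,3-bis(benzyloxy)-5-fluorobenzene | Fc1cc(OCc2ccccc2)cc(OCc2ccccc2)c1 | intermediate
4 | 2,4-bis(benzyloxy)-6-fluorobenzaldehyde | O=Cc1c(F)cc(OCc2ccccc2)cc1OCc1ccccc1 | intermediate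
5 | [2,4-bis(benzyloxy)-6-fluorophenyl]methanol | OCc1c(F)cc(OCc2ccccc2)cc1OCc1ccccc1 | intermediate
6 | 1,5-bis(benzyloxy)-2-(bromomethyl)-3-fluorobenzene | BrCc1c(F)cc(OCc2ccccc2)cc1OCc1ccccc1 | intermediate
7 | 2-(trimethylsilyl)-1,3-dithiane | C[Si](C)(C)C1SCCCS1 | starting material
8 | 2-[2,4-bis(benzyloxy)-6-fluorobenzyl]-2-(trimethylsilyl)-1,3-dithiane | C[Si](C)(C)C1(Cc2c(F)cc(OCc3ccccc3)cc2OCc2ccccc2)SCCCS1 | intermediate
9 | 3,4-bis(benzyloxy)benzaldehyde | O=Cc1ccc(OCc2ccccc2)c(OCc2ccccc2)c1 | starting material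
10 | caesium [3,4-bis(benzyloxy)phenyl]{2-[2,4-bis(benzyloxy)-6-fluorobenzyl]-1,3-dithian-2-yl}methanolate, racemic | [Cs+].[O-]C(c1ccc(OCc2ccccc2)c(OCc2ccccc2)c1)C1(Cc2c(F)cc(OCc3ccccc3)cc2OCc2ccccc2)SCCCS1 | intermediate (not isolated)
11 | (±)-5,7-bis(benzyloxy)-2-[3,4-bis(benzyloxy)phenyl]spiro[chromane-3,2'-[1,3]dithiane] | C1CSC2(SC1)Cc1c(OCc3ccccc3)cc(OCc3ccccc3)cc1OC2c1ccc(OCc3ccccc3)c(OCc3ccccc3)c1 | intermediate
12 | (±)-5,7-bis(benzyloxy)-2-[3,4-bis(benzyloxy)phenyl]chroman-3-one | O=C1Cc2c(OCc3ccccc3)cc(OCc3ccccc3)cc2OC1c1ccc(OCc3ccccc3)c(OCc3ccccc3)c1 | intermediate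
13 | (2R,3R)-5,7-bis(benzyloxy)-2-[3,4-bis(benzyloxy)phenyl]chroman-3-ol | c1c(OCc5ccccc5)cc(OCc5ccccc5)c2c1O[C@H](c1ccc(OCc5ccccc5)c(OCc5ccccc5)c1)[C@H](O)C2 | intermediate
14 | benzyl bromide | BrCc1ccccc1 | starting material
15 | (2R,3R)-3,5,7-tris(benzyloxy)-2-[3,4-bis(benzyloxy)phenyl]chromane | c1c(OCc5ccccc5)cc(OCc5ccccc5)c2c1O[C@H](c1ccc(OCc5ccccc5)c(OCc5ccccc5)c1)[C@H](OCc5ccccc5)C2 | intermediate
16 | (2R,3R)-3,5,7-tris(benzyloxy)-2-[3,4-bis(benzyloxy)phenyl]-8-bromochromane | Brc1c(OCc5ccccc5)cc(OCc5ccccc5)c2c1O[C@H](c1ccc(OCc5ccccc5)c(OCc5ccccc5)c1)[C@H](OCc5ccccc5)C2 | intermediate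
17 | 7-hydroxy-4H-chromen-4-one | O=c1ccoc2cc(O)ccc12 | starting material
18 | 7-(benzyloxy)-4H-chromen-4-one | O=c1ccoc2cc(OCc3ccccc3)ccc12 | intermediate
19 | [4-(benzyloxy)phenyl]boronic acid | OB(O)c1ccc(OCc2ccccc2)cc1 | starting material
20 | (2S)-7-(benzyloxy)-2-[4-(benzyloxy)phenyl]chroman-4-one | O(Cc5ccccc5)c1ccc([C@@H]2CC(=O)c3ccc(OCc5ccccc5)cc3O2)cc1 | intermediate
21 | 8-lithio derivative of 15 | [Li]c1c(OCc5ccccc5)cc(OCc5ccccc5)c2c1O[C@H](c1ccc(OCc5ccccc5)c(OCc5ccccc5)c1)[C@H](OCc5ccccc5)C2 | intermediate (not isolated)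
22 | (2S)-7-(benzyloxy)-2-[4-(benzyloxy)phenyl]-4-{(2R,3R)-3,5,7-tris(benzyloxy)-2-[3,4-bis(benzyloxy)phenyl]chroman-8-yl}chroman-4-ol, both C4 epimers | O(Cc5ccccc5)c1ccc([C@@H]2CC(O)(c3c(OCc5ccccc5)cc(OCc5ccccc5)c4c3O[C@H](c3ccc(OCc5ccccc5)c(OCc5ccccc5)c3)[C@H](OCc5ccccc5)C4)c3ccc(OCc5ccccc5)cc3O2)cc1 | intermediate
23 | (2R,3R)-3,5,7-tris(benzyloxy)-2-[3,4-bis(benzyloxy)phenyl]-8-{(2S,4S)-7-(benzyloxy)-2-[4-(benzyloxy)phenyl]chroman-4-yl}chromane | O(Cc5ccccc5)c1ccc([C@@H]2C[C@H](c3c(OCc5ccccc5)cc(OCc5ccccc5)c4c3O[C@H](c3ccc(OCc5ccccc5)c(OCc5ccccc5)c3)[C@H](OCc5ccccc5)C4)c3ccc(OCc5ccccc5)cc3O2)cc1 | intermediate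
24 | (2R,3R)-2-(3,4-dihydroxyphenyl)-8-[(2S,4S)-7-hydroxy-2-(4-hydroxyphenyl)chroman-4-yl]chromane-3,5,7-triol | Oc1ccc([C@@H]2C[C@H](c3c(O)cc(O)c4c3O[C@H](c3ccc(O)c(O)c3)[C@H](O)C4)c3ccc(O)cc3O2)cc1 | target

**Count**
Total steps: 15. Longest linear sequence: 13 steps (steps 1 to 10, then 13, 14 and 15); steps 11 and 12 form the side branch to 20.

**Steps most likely to fail**

Step 6 (proposed new method). Risk: protodesilylation of 8 by traces of water in place of addition, reversion of the alkoxide adduct, or an alkoxide too weakly nucleophilic under fluoride conditions to displace the aryl fluoride. Fallback with known reactions, the two bonds made in separate operations and in another order: 1,3-dithiane is lithiated (n-BuLi, THF, −30 °C) and added to 9 to give [3,4-bis(benzyloxy)phenyl](1,3-dithian-2-yl)methanol F1. Its O,C-dianion (n-BuLi, 2.1 equiv, THF, −30 °C) is alkylated at carbon by 6 to give {2-[2,4-bis(benzyloxy)-6-fluorobenzyl]-1,3-dithian-2-yl}[3,4-bis(benzyloxy)phenyl]methanol F2. KH in DMF (0 → 60 °C) then closes ring C by the documented alkoxide SNAr. The fallback sets out from 9 and 6 and comes back to the route at 11.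

Step 8. Risk: epimerisation of C2 too slow relative to reduction, poor facial discrimination by the catalyst on this ring-oxygenated ketone, or base-induced decomposition of the enolisable flavan-3-one. Fallback by resolution in place of asymmetric catalysis: 12 is reduced with LiBH(s-Bu)3 (THF, −78 °C), a reduction documented to give 2,3-cis flavan-3-ols, to give racemic cis-5,7-bis(benzyloxy)-2-[3,4-bis(benzyloxy)phenyl]chroman-3-ol F3. The enantiomers are separated by preparative chromatography on a cellulose tris(3,5-dimethylphenylcarbamate) phase. The fallback sets out from 12 and comes back at 13, which is the (2R,3R) enantiomer.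

Step 13. Risk: enolisation of 20 and opening of its pyran ring to the chalcone outrunning addition of the hindered aryl nucleophile.

**Further compounds**
F1 | step 6 | [3,4-bis(benzyloxy)phenyl](1,3-dithian-2-yl)methanol, racemic | OC(c1ccc(OCc2ccccc2)c(OCc2ccccc2)c1)C1SCCCS1
F2 | step 6 | {2-[2,4-bis(benzyloxy)-6-fluorobenzyl]-1,3-dithian-2-yl}[3,4-bis(benzyloxy)phenyl]methanol, racemic | OC(c1ccc(OCc2ccccc2)c(OCc2ccccc2)c1)C1(Cc2c(F)cc(OCc3ccccc3)cc2OCc2ccccc2)SCCCS1
F3 | step 8 | cis-5,7-bis(benzyloxy)-2-[3,4-bis(benzyloxy)phenyl]chroman-3-ol, racemate of the (2R,3R) and (2S,3S) forms | c1c(OCc5ccccc5)cc(OCc5ccccc5)c2c1O[C@H](c1ccc(OCc5ccccc5)c(OCc5ccccc5)c1)[C@H](O)C2.c1c(OCc5ccccc5)cc(OCc5ccccc5)c2c1O[C@@H](c1ccc(OCc5ccccc5)c(OCc5ccccc5)c1)[C@@H](O)C2
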